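## Retrosynthetic overview

1. The imidazole is the only ring to build, and it is closed last. NH4OAc supplies N1 and forms the N1–C5 and N1–C2 bonds from the α-acylamino ketone ArCH2CH2CH(NHCOR)C(O)CH3 (R = 4-acetoxybutyl).
2. The key disconnection is the future C4–C5 bond of the imidazole. Both carbons start as electrophilic C=X carbons (acetaldehyde C=O and N-acylimine C=N), so a thiazolium carbene inverts acetaldehyde into an acetyl anion (Breslow intermediate).
3. The enolisable N-acylimine is released in situ from an α-amido sulfone. That sulfone is assembled from 5-acetoxypentanamide, 3-(3,4-dimethoxyphenyl)propanal and p-toluenesulfinic acid.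
4. The amide comes from δ-valerolactone (NH3, then Ac2O). The aldehyde comes from commercial 3-(3,4-dimethoxyphenyl)propan-1-ol.

Assumption: the target SMILES holds no stereocentre, so the compound is achiral and no enantiocontrol is needed. The racemic stereocentres of 6 and 9 vanish on aromatisation, and the two N–H tautomers of the imidazole are one compound.

## Route

Step 1
Reactants: 1 δ-valerolactone
Product: 3 5-acetoxypentanamide (5-amino-5-oxopentyl acetate), via 5-hydroxypentanamide 2 (not isolated)
Conditions: NH3 (7 M in MeOH), rt, 16 h; evaporate; Ac2O (1.2 equiv), DMAP (5 mol%), pyridine, 0 °C to rt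
Reagents that add atoms: ammonia, N; acetic anhydride, CC(=O)OC(C)=O
Why: Lactone aminolysis by ammonia is clean, and the primary alcohol of 2 is far more nucleophilic than the primary carboxamide, so the DMAP-catalysed O-acetylation (nucleophilic acyl substitution) is chemoselective; no stereocentre is formed.

Step 2
Reactants: 4 3-(3,4-dimethoxyphenyl)propan-1-ol
Product: 5 3-(3,4-dimethoxyphenyl)propanal
Conditions: TEMPO (10 mol%), PhI(OAc)2 (1.1 equiv), CH2Cl2, rt, 3 h
Reagents that add atoms: none
Why: The TEMPO/PhI(OAc)2 oxoammonium oxidation stops at the aldehyde under water-free, nearly neutral conditions and leaves the electron-rich dimethoxyphenyl ring untouched; no stereocentre is formed.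

Step 3
Reactants: 3 5-acetoxypentanamide; 5 3-(3,4-dimethoxyphenyl)propanal
Product: 6 5-({3-(3,4-dimethoxyphenyl)-1-[(4-methylphenyl)sulfonyl]propyl}amino)-5-oxopentyl acetate (racemic α-amido sulfone)
Conditions: p-TolSO2H (1.1 equiv), MgSO4, CH2Cl2, rt, 24 h
Reagents that add atoms: p-toluenesulfinic acid, Cc1ccc(cc1)S(=O)O
Why: In this three-component Mannich-type amidoalkylation (α-amido sulfone formation) the amide and aldehyde give an N-acyliminium ion that the soft sulfinate captures at once while MgSO4 binds the water, the weak acid avoids Friedel–Crafts closure onto the dimethoxyphenyl ring, and the new stereocentre is racemic and erased in step 4.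

Step 4
Reactants: 6 α-amido sulfone; 7 acetaldehyde
Product: 10 O-acetylcypholophine (4-{4-[2-(3,4-dimethoxyphenyl)ethyl]-5-methyl-1H-imidazol-2-yl}butyl acetate), via N-acylimine 8 (not isolated), via amido ketone 9 (not isolated)
Conditions: 7 (5 equiv), 3-benzyl-5-(2-hydroxyethyl)-4-methylthiazolium chloride (20 mol%), Et3N (10 equiv), CH2Cl2, 35 °C, sealed tube, 12 h; evaporate; NH4OAc (20 equiv), AcOH, 110 °C, 3 h
Reagents that add atoms: ammonium acetate, CC(=O)[O-].[NH4+]
Why: Proposed new method: Et3N expels sulfinate from 6 to feed the N-acylimine 8 at low concentration while the thiazol-2-ylidene turns excess acetaldehyde into its Breslow intermediate (acetyl anion equivalent), which attacks the much more electrophilic C=N carbon faster than a second aldehyde and gives 9 after loss of the catalyst; the closest known reaction is the thiazolium-catalysed aldehyde/acylimine cross-coupling (aza-benzoin) of aryl-derived amido sulfones with its one-pot Davidson-type NH4OAc cyclodehydration to imidazoles, and the extension to an enolisable alkyl acylimine rests on the fact that such imines released from amido sulfones are trapped by carbon nucleophiles (aza-Henry, Mannich) faster than they tautomerise to enamides; AcOH as solvent makes any acetate exchange degenerate, excess NH4OAc suppresses oxazole formation, and the racemic centre of 9 disappears on aromatisation.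

## Compound list

1 | δ-valerolactone (tetrahydro-2H-pyran-2-one) | O=C1CCCCO1 | starting material
2 | 5-hydroxypentanamide | NC(=O)CCCCO | intermediate
3 | 5-acetoxypentanamide (5-amino-5-oxopentyl acetate) | CC(=O)OCCCCC(N)=O | intermediate
4 | 3-(3,4-dimethoxyphenyl)propan-1-ol | COc1ccc(CCCO)cc1OC | starting material
5 | 3-(3,4-dimethoxyphenyl)propanal | COc1ccc(CCC=O)cc1OC | intermediate
6 | 5-({3-(3,4-dimethoxyphenyl)-1-[(4-methylphenyl)sulfonyl]propyl}amino)-5-oxopentyl acetate (racemic) | COc1ccc(CCC(NC(=O)CCCCOC(C)=O)S(=O)(=O)c2ccc(C)cc2)cc1OC | intermediate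
7 | acetaldehyde | CC=O | starting material
8 | 5-{[(E)-3-(3,4-dimethoxyphenyl)propylidene]amino}-5-oxopentyl acetate (N-acylimine) | COc1ccc(CC/C=N/C(=O)CCCCOC(C)=O)cc1OC | intermediate
9 | 5-{[1-(3,4-dimethoxyphenyl)-4-oxopentan-3-yl]amino}-5-oxopentyl acetate (racemic amido ketone) | COc1ccc(CCC(NC(=O)CCCCOC(C)=O)C(C)=O)cc1OC | intermediate
10 | O-acetylcypholophine | COc1ccc(CCc2nc(CCCCOC(C)=O)[nH]c2C)cc1OC | target

## Step count and risks

Total step count: 4.
Longest linear sequence: 3 steps (1 → 3 → 6 → 10, or 4 → 5 → 6 → 10).

**Step 4 (highest risk).**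
- **Failure mode:** N-acylimine 8 may tautomerise to its enamide, or acetaldehyde may be lost as acetoin, before the C–C bond forms.
- **Change of approach:** the catalytic acetyl anion is replaced by a stoichiometric one, the nitronate of nitroethane.
- **Fallback:** it sets out from 6. Nitroethane (5 equiv) and Cs2CO3 in THF at rt release 8 and add to it in an aza-Henry reaction, which is well behaved for alkyl-derived amido sulfones. This gives the nitro amide 5-{[1-(3,4-dimethoxyphenyl)-4-nitropentan-3-yl]amino}-5-oxopentyl acetate F1 as a diastereomer mixture. KOt-Bu (1.0 equiv, THF, 0 °C) converts it into potassium 3-(5-acetoxypentanamido)-5-(3,4-dimethoxyphenyl)pentane-2-nitronate F2. KMnO4/MgSO4 in water at 0 °C cleaves F2 within minutes (oxidative Nef reaction).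
- **Return:** the route is rejoined at amido ketone 9, which is heated with NH4OAc in AcOH as in the second half of step 4.

**Step 3.**
- **Failure mode:** the three-component equilibrium may be unfavourable, the product may be a non-crystalline oil, or the N-acyliminium ion may close onto the electron-rich ring.
- **Change of approach:** the roles of the two aldehydes are exchanged.
- **Fallback:** it sets out from 3, which is condensed with acetaldehyde 7 and p-TolSO2H. Acetaldehyde is small and carries no internal arene nucleophile. This gives 5-({1-[(4-methylphenyl)sulfonyl]ethyl}amino)-5-oxopentyl acetate F3. The thiazolium chloride and Et3N release 5-{[(E)-ethylidene]amino}-5-oxopentyl acetate F4, and aldehyde 5 is now the partner converted into the Breslow intermediate. The product is the regioisomeric amido ketone 5-{[5-(3,4-dimethoxyphenyl)-3-oxopentan-2-yl]amino}-5-oxopentyl acetate F5.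
- **Return:** NH4OAc in AcOH at 110 °C closes F5 to the same N–H imidazole, so the route is rejoined at 10.

**Step 1.**
- **Failure mode:** hydroxy amide 2 is very polar and may relactonise on concentration, and imide formation is possible with Ac2O.
- **Change of approach:** the acetate is installed first and the amide is made last, so 2 is never handled.
- **Fallback:** it sets out from 1. NaOH (1.0 equiv, H2O, rt) gives sodium 5-hydroxypentanoate F6. Evaporation, Ac2O/pyridine and acidification with HCl give 5-acetoxypentanoic acid F7. 1,1'-Carbonyldiimidazole in THF gives the acyl imidazole 5-(1H-imidazol-1-yl)-5-oxopentyl acetate F8.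
- **Return:** NH3 (0.5 M in dioxane, 0 °C) converts F8 into 3, where the route is rejoined.

## Further compounds

F1 | step 4 | 5-{[1-(3,4-dimethoxyphenyl)-4-nitropentan-3-yl]amino}-5-oxopentyl acetate (diastereomer mixture, racemic) | COc1ccc(CCC(NC(=O)CCCCOC(C)=O)C(C)[N+](=O)[O-])cc1OC
F2 | step 4 | potassium 3-(5-acetoxypentanamido)-5-(3,4-dimethoxyphenyl)pentane-2-nitronate (racemic) | [K+].CC(=[N+]([O-])[O-])C(CCc1ccc(OC)c(OC)c1)NC(=O)CCCCOC(C)=O
F3 | step 3 | 5-({1-[(4-methylphenyl)sulfonyl]ethyl}amino)-5-oxopentyl acetate (racemic) | CC(NC(=O)CCCCOC(C)=O)S(=O)(=O)c1ccc(C)cc1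
F4 | step 3 | 5-{[(E)-ethylidene]amino}-5-oxopentyl acetate | C/C=N/C(=O)CCCCOC(C)=O
F5 | step 3 | 5-{[5-(3,4-dimethoxyphenyl)-3-oxopentan-2-yl]amino}-5-oxopentyl acetate (racemic) | COc1ccc(CCC(=O)C(C)NC(=O)CCCCOC(C)=O)cc1OC
F6 | step 1 | sodium 5-hydroxypentanoate | [Na+].[O-]C(=O)CCCCO
F7 | step 1 | 5-acetoxypentanoic acid | CC(=O)OCCCCC(=O)O
F8 | step 1 | 5-(1H-imidazol-1-yl)-5-oxopentyl acetate | CC(=O)OCCCCC(=O)n1ccnc1
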